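The plan forms the C1–C7 bond last among the ring bonds (target numbered as a bicyclo[3.2.1]oct-2-ene: C1 allyl-bearing bridgehead, C7 the CHMe carbon, C8 the ketone). C7 is read as the inner carbon of a vinyl group and C1 as the β-carbon of a cyclohexenone whose carbonyl is C3. An iron hydride places a hydrogen atom on the vinyl terminus, creating the C7 methyl group, and the C7 radical adds 5-exo to C1, closing the cyclopentane ring C1–C8–C5–C6–C7 and setting C1 and C7. The precursor is a monocyclic bromo-enedione ketal whose C5 and C6 stereocentres come from an asymmetric Claisen rearrangement; bromine holds the place of the allyl group.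

Key step: step 6

Remark 1: locants C1–C8 in the Why lines are those of target 14 and are used for the same carbons in the monocyclic precursors.
Remark 2 (assumption): the antipode of the bis(oxazoline) ligand in step 5 is the one that delivers the (3S,1′R) isomer 8; all later stereocentres follow from it.

Step 1
Reactants: 1 2-hydroxy-3,4-dimethoxybenzaldehyde
Product: 2 5-bromo-2-hydroxy-3,4-dimethoxybenzaldehyde
Conditions: NBS, MeCN, 0 °C to rt
Reagents that add atoms: N-bromosuccinimide, O=C1CCC(=O)N1Br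
Why: Electrophilic aromatic bromination should go to the ring position para to the free hydroxyl, ortho to a methoxy group and meta to the formyl group, where all directing effects converge; this carbon becomes C1.

Step 2
Reactants: 2 5-bromo-2-hydroxy-3,4-dimethoxybenzaldehyde; 3 (2E)-3-(3,4,5-trimethoxyphenyl)prop-2-en-1-ol
Product: 4 5-bromo-3,4-dimethoxy-2-{[(2E)-3-(3,4,5-trimethoxyphenyl)prop-2-en-1-yl]oxy}benzaldehyde
Conditions: PPh3, DIAD, THF, 0 °C to rt
Reagents that add atoms: none
Why: Mitsunobu etherification, in which the acidic salicylaldehyde-type phenol displaces the activated primary allylic alcohol by SN2 and the E alkene is kept.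

Step 3
Reactants: 4 5-bromo-3,4-dimethoxy-2-{[(2E)-3-(3,4,5-trimethoxyphenyl)prop-2-en-1-yl]oxy}benzaldehyde
Product: 6 5-bromo-3,4-dimethoxy-2-{[(2E)-3-(3,4,5-trimethoxyphenyl)prop-2-en-1-yl]oxy}phenol, via aryl formate 5 (not isolated)
Conditions: 30% H2O2, B(OH)3, cat. H2SO4, THF, rt; then aq. NaHCO3
Reagents that add atoms: hydrogen peroxide, OO
Why: Dakin oxidation (aryl migration in the peroxide adduct of an electron-rich alkoxybenzaldehyde, then formate cleavage) unveils the phenol, so the formyl group has served as a latent hydroxyl that kept the two neighbouring oxygens distinct.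

Step 4
Reactants: 6 5-bromo-3,4-dimethoxy-2-{[(2E)-3-(3,4,5-trimethoxyphenyl)prop-2-en-1-yl]oxy}phenol
Product: 7 5-bromo-3,4,4-trimethoxy-2-{[(2E)-3-(3,4,5-trimethoxyphenyl)prop-2-en-1-yl]oxy}cyclohexa-2,5-dien-1-one
Conditions: PhI(OAc)2, MeOH, 0 °C
Reagents that add atoms: methanol, CO
Why: Oxidative dearomatization of a para-methoxyphenol, in which methanol adds at the methoxylated para carbon (future C8) to give the para-quinone monoketal and leaves an allyl vinyl ether next to the C3 carbonyl.

Step 5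
Reactants: 7 5-bromo-3,4,4-trimethoxy-2-{[(2E)-3-(3,4,5-trimethoxyphenyl)prop-2-en-1-yl]oxy}cyclohexa-2,5-dien-1-one
Product: 8 (3S)-5-bromo-3,4,4-trimethoxy-3-[(1R)-1-(3,4,5-trimethoxyphenyl)prop-2-en-1-yl]cyclohex-5-ene-1,2-dione
Conditions: Cu(OTf)2 (10 mol %), (S,S)-t-Bu-box (11 mol %), 4 Å MS, CH2Cl2, rt
Reagents that add atoms: none
Why: Catalytic asymmetric Claisen rearrangement of a 2-acyl allyl vinyl ether, in which the ether oxygen and the C3 carbonyl chelate the chiral divalent copper Lewis acid, the chair transition state with the E-cinnamyl unit sets C5 and C6 in the required relative sense, and the ligand sets the absolute sense.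

Step 6
Reactants: 8 (3S)-5-bromo-3,4,4-trimethoxy-3-[(1R)-1-(3,4,5-trimethoxyphenyl)prop-2-en-1-yl]cyclohex-5-ene-1,2-dione
Product: 9 (1S,5S,6S,7R)-5-bromo-1,8,8-trimethoxy-6-methyl-7-(3,4,5-trimethoxyphenyl)bicyclo[3.2.1]octane-2,3-dione
Conditions: Fe(acac)3 (30 mol %), PhSiH3, EtOH/(CH2OH)2, 60 °C
Reagents that add atoms: none
Why: Fe(acac)3 and PhSiH3 form an iron hydride that transfers a hydrogen atom to the terminal CH2 of the only unactivated alkene (Markovnikov), the secondary C7 radical adds to C1, the β-carbon of the C3 enone, and the α-keto radical at C2 is then reduced and protonated; the closest known reaction type is the iron-mediated reductive olefin coupling (hydrogen-atom-transfer Giese reaction) run intramolecularly. The cyclopentane ring C1–C8–C5–C6–C7 closes in the 5-exo-trig mode. C1 is fixed by the tether, because the side chain on C5 reaches only one face of the ring, and C7 is set in the transition state, where its methyl group should turn away from the aryl group on C6 and from the concave face of the ring (methyl exo, trans to aryl). Regioselectivity is secured because C1 is the only Giese position: C2 is α to the carbonyl and C8 is a saturated ketal. Chemoselectivity is secured by the bromine, which stands in for the allyl group (a second terminal alkene would compete for the iron hydride) and should stay on C1 because its loss from the adduct would create a bridgehead alkene forbidden by the Bredt rule.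

Step 7
Reactants: 9 (1S,5S,6S,7R)-5-bromo-1,8,8-trimethoxy-6-methyl-7-(3,4,5-trimethoxyphenyl)bicyclo[3.2.1]octane-2,3-dione
Product: 10 (1S,5R,6S,7R)-1,8,8-trimethoxy-6-methyl-5-(prop-2-en-1-yl)-7-(3,4,5-trimethoxyphenyl)bicyclo[3.2.1]octane-2,3-dione
Conditions: allylSnBu3, AIBN (cat.), PhH, 80 °C
Reagents that add atoms: allyltributylstannane, C=CC[Sn](CCCC)(CCCC)CCCC
Why: Keck radical allylation, in which the tin radical abstracts the bridgehead bromine and the bridgehead radical adds to the allylstannane with loss of the tin radical; a bridgehead cannot invert, so C1 keeps its configuration.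

Step 8
Reactants: 10 (1S,5R,6S,7R)-1,8,8-trimethoxy-6-methyl-5-(prop-2-en-1-yl)-7-(3,4,5-trimethoxyphenyl)bicyclo[3.2.1]octane-2,3-dione
Product: 11 (1R,5S,6S,7R)-3-hydroxy-1-methoxy-6-methyl-5-(prop-2-en-1-yl)-7-(3,4,5-trimethoxyphenyl)bicyclo[3.2.1]oct-3-ene-2,8-dione
Conditions: TFA/H2O (9:1), CH2Cl2, 0 °C to rt
Reagents that add atoms: water, O
Why: Acid-catalysed ketal hydrolysis should unmask the C8 ketone, and the 1,2-diketone should rest as its enol (diosphenol) toward C2, the only α-carbon that carries hydrogen.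

Step 9
Reactants: 11 (1R,5S,6S,7R)-3-hydroxy-1-methoxy-6-methyl-5-(prop-2-en-1-yl)-7-(3,4,5-trimethoxyphenyl)bicyclo[3.2.1]oct-3-ene-2,8-dione
Product: 12 (1R,5S,6S,7R)-1,3-dimethoxy-6-methyl-5-(prop-2-en-1-yl)-7-(3,4,5-trimethoxyphenyl)bicyclo[3.2.1]oct-3-ene-2,8-dione
Conditions: MeI, K2CO3, acetone, rt
Reagents that add atoms: iodomethane, CI
Why: O-Alkylation of the diosphenol gives the C3 methyl enol ether with the C2=C3 double bond already in place, since no other enol can form.

Step 10
Reactants: 12 (1R,5S,6S,7R)-1,3-dimethoxy-6-methyl-5-(prop-2-en-1-yl)-7-(3,4,5-trimethoxyphenyl)bicyclo[3.2.1]oct-3-ene-2,8-dione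
Product: 13 (1S,4R,5S,6R,7S)-4-hydroxy-3,5-dimethoxy-7-methyl-1-(prop-2-en-1-yl)-6-(3,4,5-trimethoxyphenyl)bicyclo[3.2.1]oct-2-en-8-one
Conditions: NaBH4, CeCl3·7H2O, MeOH, −78 °C
Reagents that add atoms: none
Why: Luche 1,2-reduction, in which hydride should attack the conjugated C4 carbonyl from the face of the C8 bridge, away from the endo aryl group on C6, to give the 4R alcohol, while the C8 ketone between two quaternary carbons should react more slowly.

Step 11
Reactants: 13 (1S,4R,5S,6R,7S)-4-hydroxy-3,5-dimethoxy-7-methyl-1-(prop-2-en-1-yl)-6-(3,4,5-trimethoxyphenyl)bicyclo[3.2.1]oct-2-en-8-one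
Product: 14 (1S,4R,5S,6R,7S)-3,5-dimethoxy-7-methyl-8-oxo-1-(prop-2-en-1-yl)-6-(3,4,5-trimethoxyphenyl)bicyclo[3.2.1]oct-2-en-4-yl acetate
Conditions: Ac2O, pyridine, DMAP (cat.), CH2Cl2, rt
Reagents that add atoms: acetic anhydride, CC(=O)OC(C)=O
Why: DMAP-catalysed acylation of the secondary allylic alcohol, with no change at any stereocentre.

Compound list
1 | 2-hydroxy-3,4-dimethoxybenzaldehyde | O=Cc1ccc(OC)c(OC)c1O | starting material
2 | 5-bromo-2-hydroxy-3,4-dimethoxybenzaldehyde | O=Cc1cc(Br)c(OC)c(OC)c1O | intermediate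
3 | (2E)-3-(3,4,5-trimethoxyphenyl)prop-2-en-1-ol | OC/C=C/c1cc(OC)c(OC)c(OC)c1 | starting material
4 | 5-bromo-3,4-dimethoxy-2-{[(2E)-3-(3,4,5-trimethoxyphenyl)prop-2-en-1-yl]oxy}benzaldehyde | O=Cc1cc(Br)c(OC)c(OC)c1OC/C=C/c1cc(OC)c(OC)c(OC)c1 | intermediate
5 | 5-bromo-3,4-dimethoxy-2-{[(2E)-3-(3,4,5-trimethoxyphenyl)prop-2-en-1-yl]oxy}phenyl formate (not isolated) | O=COc1cc(Br)c(OC)c(OC)c1OC/C=C/c1cc(OC)c(OC)c(OC)c1 | intermediate
6 | 5-bromo-3,4-dimethoxy-2-{[(2E)-3-(3,4,5-trimethoxyphenyl)prop-2-en-1-yl]oxy}phenol | Oc1cc(Br)c(OC)c(OC)c1OC/C=C/c1cc(OC)c(OC)c(OC)c1 | intermediate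
7 | 5-bromo-3,4,4-trimethoxy-2-{[(2E)-3-(3,4,5-trimethoxyphenyl)prop-2-en-1-yl]oxy}cyclohexa-2,5-dien-1-one | O=C1C=C(Br)C(OC)(OC)C(OC)=C1OC/C=C/c1cc(OC)c(OC)c(OC)c1 | intermediate
8 | (3S)-5-bromo-3,4,4-trimethoxy-3-[(1R)-1-(3,4,5-trimethoxyphenyl)prop-2-en-1-yl]cyclohex-5-ene-1,2-dione | BrC1=CC(=O)C(=O)[C@](OC)(C1(OC)OC)[C@@H](c1cc(OC)c(OC)c(OC)c1)C=C | intermediate
9 | (1S,5S,6S,7R)-5-bromo-1,8,8-trimethoxy-6-methyl-7-(3,4,5-trimethoxyphenyl)bicyclo[3.2.1]octane-2,3-dione | Br[C@]12CC(=O)C(=O)[C@](OC)(C1(OC)OC)[C@@H](c1cc(OC)c(OC)c(OC)c1)[C@@H]2C | intermediate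
10 | (1S,5R,6S,7R)-1,8,8-trimethoxy-6-methyl-5-(prop-2-en-1-yl)-7-(3,4,5-trimethoxyphenyl)bicyclo[3.2.1]octane-2,3-dione | C=CC[C@]12CC(=O)C(=O)[C@](OC)(C1(OC)OC)[C@@H](c1cc(OC)c(OC)c(OC)c1)[C@@H]2C | intermediate
11 | (1R,5S,6S,7R)-3-hydroxy-1-methoxy-6-methyl-5-(prop-2-en-1-yl)-7-(3,4,5-trimethoxyphenyl)bicyclo[3.2.1]oct-3-ene-2,8-dione (enol form of the trione) | C=CC[C@]12C=C(O)C(=O)[C@](OC)(C1=O)[C@@H](c1cc(OC)c(OC)c(OC)c1)[C@@H]2C | intermediate
12 | (1R,5S,6S,7R)-1,3-dimethoxy-6-methyl-5-(prop-2-en-1-yl)-7-(3,4,5-trimethoxyphenyl)bicyclo[3.2.1]oct-3-ene-2,8-dione | C=CC[C@]12C=C(OC)C(=O)[C@](OC)(C1=O)[C@@H](c1cc(OC)c(OC)c(OC)c1)[C@@H]2C | intermediate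
13 | (1S,4R,5S,6R,7S)-4-hydroxy-3,5-dimethoxy-7-methyl-1-(prop-2-en-1-yl)-6-(3,4,5-trimethoxyphenyl)bicyclo[3.2.1]oct-2-en-8-one | C=CC[C@]12C=C(OC)[C@@H](O)[C@](OC)(C1=O)[C@@H](c1cc(OC)c(OC)c(OC)c1)[C@@H]2C | intermediate
14 | (1S,4R,5S,6R,7S)-3,5-dimethoxy-7-methyl-8-oxo-1-(prop-2-en-1-yl)-6-(3,4,5-trimethoxyphenyl)bicyclo[3.2.1]oct-2-en-4-yl acetate (CNP0181407.1) | C=CC[C@]12C=C(OC)[C@@H](OC(C)=O)[C@](OC)(C1=O)[C@@H](c1cc(OC)c(OC)c(OC)c1)[C@@H]2C | target

Total step count: 11. Longest linear sequence: 11 steps (1 to 14); 3 enters at step 2.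

Steps most likely to fail

Step 6 (key step). The C7 radical may be reduced before it cyclises, which would simply hydrogenate the vinyl group. The hydride system may also attack the bromo-enedione, or the methyl group may end endo because of the C8 ketal. The fallback separates radical formation from the metal hydride. It sets out from 8, where a Mukaiyama hydration of the vinyl group (Co(acac)2, PhSiH3, O2, i-PrOH) should give the secondary alcohol F1 as a mixture at the carbinol carbon. Acylation with PhOC(S)Cl and pyridine gives the phenyl thionocarbonate F2. Treatment with (TMS)3SiH and Et3B/air in toluene at 0 °C (Barton–McCombie conditions) then releases the same C7 radical slowly and at low temperature, and its 5-exo Giese cyclisation comes back to the route at 9.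

Step 5. The Lewis acid may ionise the cinnamyl ether to an ion pair, with loss of enantio- and diastereocontrol, or the rearrangement may pass through a boat transition state. The fallback forms the C5–C6 bond by intermolecular allylic alkylation instead. It sets out from 7, where Pd(PPh3)4 and morpholine in THF remove the cinnamyl group and give the diosphenol F3. The cinnamyl methyl carbonate F4 is made from 3 with ClCO2Me and pyridine. An iridium-catalysed, branched-selective asymmetric allylic alkylation of F3 with F4 ([Ir(cod)Cl]2, chiral binaphthol-derived phosphoramidite, Cs2CO3, THF, rt) then sets the benzylic centre under catalyst control and comes back to the route at 8.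

Step 10. The bridging C8 ketone may be reduced along with the C4 carbonyl. The fallback accepts this and corrects it afterwards. It sets out from 12, where excess NaBH4 with CeCl3·7H2O in MeOH at 0 °C reduces both ketones to the diol F5. Acetylation of the less hindered allylic C4 hydroxyl (Ac2O, pyridine, −20 °C) gives the hydroxy acetate F6, whose C8 carbinol lies between two quaternary carbons and should not acylate. Dess–Martin oxidation of that carbinol comes back to the route at 14.

Further compounds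
F1 | step 6 | (3S)-5-bromo-3-[(1S)-2-hydroxy-1-(3,4,5-trimethoxyphenyl)propyl]-3,4,4-trimethoxycyclohex-5-ene-1,2-dione (both carbinol epimers) | BrC1=CC(=O)C(=O)[C@](OC)(C1(OC)OC)[C@@H](c1cc(OC)c(OC)c(OC)c1)C(C)O
F2 | step 6 | O-phenyl thionocarbonate of the side-chain alcohol of F1 | BrC1=CC(=O)C(=O)[C@](OC)(C1(OC)OC)[C@@H](c1cc(OC)c(OC)c(OC)c1)C(C)OC(=S)Oc1ccccc1
F3 | step 5 | 5-bromo-2-hydroxy-3,4,4-trimethoxycyclohexa-2,5-dien-1-one | O=C1C=C(Br)C(OC)(OC)C(OC)=C1O
F4 | step 5 | methyl (2E)-3-(3,4,5-trimethoxyphenyl)prop-2-en-1-yl carbonate | COC(=O)OC/C=C/c1cc(OC)c(OC)c(OC)c1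
F5 | step 10 | (1S,4R,5R,6R,7S)-3,5-dimethoxy-7-methyl-1-(prop-2-en-1-yl)-6-(3,4,5-trimethoxyphenyl)bicyclo[3.2.1]oct-2-ene-4,8-diol (C8 configuration not assigned) | C=CC[C@]12C=C(OC)[C@@H](O)[C@](OC)(C1O)[C@@H](c1cc(OC)c(OC)c(OC)c1)[C@@H]2C
F6 | step 10 | (1S,4R,5R,6R,7S)-8-hydroxy-3,5-dimethoxy-7-methyl-1-(prop-2-en-1-yl)-6-(3,4,5-trimethoxyphenyl)bicyclo[3.2.1]oct-2-en-4-yl acetate (C8 configuration not assigned) | C=CC[C@]12C=C(OC)[C@@H](OC(C)=O)[C@](OC)(C1O)[C@@H](c1cc(OC)c(OC)c(OC)c1)[C@@H]2C
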